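**Plan**

- Retrosynthetically, C4–H of the 6,7-dimethoxycoumarin is first returned to C4–OH; the pyranone ring of that 4-hydroxycoumarin is then cut at C2–C3 and C2–O1, which takes C2 out as a carbonate carbon.
- This is possible because C2 is a carbonyl carbon held between ring oxygen O1 and C3, and C3 carries the umbelliferyl ether oxygen and lies alpha to the former ketone carbon C4. One carbonate can therefore acylate both a phenol oxygen and an acidic aryloxymethyl ketone CH2.
- The remaining 2-hydroxyaryl aryloxymethyl ketone is cut at the aryl–C(=O) bond (C-acylation of 3,4-dimethoxyphenol) and at the O–CH2 bond (alkylation of umbelliferone).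
- Forward: the umbelliferone bicycle is bought intact, the OCH2CO2H chain is attached to it, the chain is joined to the dimethoxyphenol ring, the second pyranone ring is closed with diethyl carbonate, and the C4 oxygen is removed through its triflate.
- The target is achiral, with no stereocentre and no configurable double bond, so no stereochemistry has to be set.

Key step: step 4

Remark on the chemistry: the two-carbon linker is brought in as a tert-butyl ester so that the acid is freed by acid and the lactone of the umbelliferone unit never meets hydroxide.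

**Route**

Step 1
Reactants: 1 umbelliferone (7-hydroxy-2H-chromen-2-one); 2 tert-butyl bromoacetate
Product: 3 tert-butyl 2-[(2-oxo-2H-chromen-7-yl)oxy]acetate
Conditions: K2CO3, acetone, reflux
Reagents that add atoms: none
Why: Williamson ether synthesis, in which the acidic 7-hydroxyl is deprotonated by K2CO3 and the phenoxide displaces bromide from the activated alpha-halo ester by SN2, while carbonate in acetone is too weak a nucleophile to open the lactone.

Step 2
Reactants: 3 tert-butyl 2-[(2-oxo-2H-chromen-7-yl)oxy]acetate
Product: 4 2-[(2-oxo-2H-chromen-7-yl)oxy]acetic acid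
Conditions: TFA, CH2Cl2, 0 °C to rt
Reagents that add atoms: none
Why: Acidolysis of a tert-butyl ester (E1 loss of the tert-butyl cation as 2-methylpropene) should free the carboxylic acid without aqueous base, so the lactone and the aryl ether stay untouched.

Step 3
Reactants: 4 2-[(2-oxo-2H-chromen-7-yl)oxy]acetic acid; 5 3,4-dimethoxyphenol
Product: 6 7-[2-(2-hydroxy-4,5-dimethoxyphenyl)-2-oxoethoxy]-2H-chromen-2-one
Conditions: BF3·OEt2 (neat, as solvent and promoter), 85 °C; then aq. NaOAc
Reagents that add atoms: none
Why: Friedel–Crafts acylation of a phenol by a free carboxylic acid in BF3·OEt2 (possibly through the aryl ester and a Fries shift) should occur at C6 of the phenol, ortho to the hydroxyl and para to the 3-methoxy group, rather than at crowded C2, and the lactone-deactivated coumarin ring of 4 should not compete as a nucleophile.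

Step 4
Reactants: 6 7-[2-(2-hydroxy-4,5-dimethoxyphenyl)-2-oxoethoxy]-2H-chromen-2-one; 7 diethyl carbonate
Product: 9 4-hydroxy-6,7-dimethoxy-3-[(2-oxo-2H-chromen-7-yl)oxy]-2H-chromen-2-one, via aryl ethyl carbonate 8 (not isolated)
Conditions: NaH (4 equiv), toluene, 0 °C to 100 °C; then 1 M HCl, rt
Reagents that add atoms: none
Why: NaH turns 6 into its phenoxide, which diethyl carbonate ethoxycarbonylates to aryl carbonate 8, and the ketone enolate, whose alpha carbon is acidified by the aryloxy substituent, then attacks the carbonate carbonyl and expels ethoxide; C-ethoxycarbonylation followed by lactonisation would converge on the same product. The closest known reaction type is the Claisen-type condensation of 2-hydroxyaryl ketones with diethyl carbonate and NaH that delivers 4-hydroxycoumarins. The pyranone ring closes by a 6-(enolendo)-exo-trig attack of C3 on the future C2, so that C2–C3 forms after C2–O1. No stereocentre is created. The step needs chemoselectivity for the phenol and ketone over the lactone and enone of the umbelliferone unit: NaH deprotonates irreversibly without acting as a nucleophile, the ethoxide released can open that lactone only to the Z-configured 2-hydroxycinnamate, which should relactonise on acidification, and the intramolecular acylation should outrun intermolecular conjugate addition. Formation of the delocalised sodium salt of the 4-hydroxycoumarin, a vinylogous carboxylate, should make the sequence irreversible.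

Step 5
Reactants: 9 4-hydroxy-6,7-dimethoxy-3-[(2-oxo-2H-chromen-7-yl)oxy]-2H-chromen-2-one
Product: 10 6,7-dimethoxy-2-oxo-3-[(2-oxo-2H-chromen-7-yl)oxy]-2H-chromen-4-yl trifluoromethanesulfonate
Conditions: Tf2O, Et3N, CH2Cl2, −20 °C to 0 °C
Reagents that add atoms: trifluoromethanesulfonic anhydride, O=S(=O)(OS(=O)(=O)C(F)(F)F)C(F)(F)F
Why: O-sulfonylation of an enol, in which the 4-hydroxycoumarin behaves as a vinylogous carboxylic acid whose triethylammonium salt is triflated on oxygen at low temperature, the standard entry to 4-(triflyloxy)coumarins, with the second lactone and the ethers inert.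

Step 6
Reactants: 10 6,7-dimethoxy-2-oxo-3-[(2-oxo-2H-chromen-7-yl)oxy]-2H-chromen-4-yl trifluoromethanesulfonate
Product: 11 daphnoretin methyl ether (6,7-dimethoxy-3-[(2-oxo-2H-chromen-7-yl)oxy]-2H-chromen-2-one)
Conditions: Pd(OAc)2 (cat.), dppf, HCO2H, Et3N, DMF, 60 °C
Reagents that add atoms: none
Why: Palladium-catalysed transfer hydrogenolysis of a vinyl triflate, in which zerovalent palladium formed from Pd(OAc)2 and dppf inserts into the C4–O bond, formate replaces triflate and loses CO2 to give a palladium hydride, and reductive elimination should form C4–H without reducing either lactone double bond.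

**Compound list**

1 | umbelliferone (7-hydroxy-2H-chromen-2-one) | Oc1ccc2ccc(=O)oc2c1 | starting material
2 | tert-butyl bromoacetate | CC(C)(C)OC(=O)CBr | starting material
3 | tert-butyl 2-[(2-oxo-2H-chromen-7-yl)oxy]acetate | CC(C)(C)OC(=O)COc1ccc2ccc(=O)oc2c1 | intermediate
4 | 2-[(2-oxo-2H-chromen-7-yl)oxy]acetic acid | OC(=O)COc1ccc2ccc(=O)oc2c1 | intermediate
5 | 3,4-dimethoxyphenol | COc1ccc(O)cc1OC | starting material
6 | 7-[2-(2-hydroxy-4,5-dimethoxyphenyl)-2-oxoethoxy]-2H-chromen-2-one | COc1cc(O)c(cc1OC)C(=O)COc1ccc2ccc(=O)oc2c1 | intermediate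
7 | diethyl carbonate | CCOC(=O)OCC | starting material
8 | ethyl 4,5-dimethoxy-2-{[(2-oxo-2H-chromen-7-yl)oxy]acetyl}phenyl carbonate | CCOC(=O)Oc1cc(OC)c(OC)cc1C(=O)COc1ccc2ccc(=O)oc2c1 | intermediate
9 | 4-hydroxy-6,7-dimethoxy-3-[(2-oxo-2H-chromen-7-yl)oxy]-2H-chromen-2-one | COc1cc2c(O)c(Oc3ccc4ccc(=O)oc4c3)c(=O)oc2cc1OC | intermediate
10 | 6,7-dimethoxy-2-oxo-3-[(2-oxo-2H-chromen-7-yl)oxy]-2H-chromen-4-yl trifluoromethanesulfonate | COc1cc2c(OS(=O)(=O)C(F)(F)F)c(Oc3ccc4ccc(=O)oc4c3)c(=O)oc2cc1OC | intermediate
11 | daphnoretin methyl ether | COc1cc2cc(Oc3ccc4ccc(=O)oc4c3)c(=O)oc2cc1OC | target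

**Step count and risks**

Total step count: 6. Longest linear sequence: 6 steps (1 → 3 → 4 → 6 → 9 → 10 → 11).

Steps most likely to fail:

1. Step 4. The ethoxide released during the condensation may attack the lactone of the umbelliferone unit faster than it recloses (ring opening followed by O-ethoxycarbonylation, or conjugate addition), or the sequence may stall after O-acylation without the carbon–carbon bond forming. The fallback sets out from acid 4 and comes back to the route at 9. Acid 4 would be esterified (EDC·HCl, DMAP, CH2Cl2) with purchased methyl 2-hydroxy-4,5-dimethoxybenzoate F1 to give methyl 4,5-dimethoxy-2-({[(2-oxo-2H-chromen-7-yl)oxy]acetyl}oxy)benzoate F2. Treatment with LiN(SiMe3)2 in THF at −78 °C to 0 °C should then trigger an intramolecular Claisen (Dieckmann-type) condensation of the aryloxyacetate enolate onto the methyl ester. This closes the same pyranone ring by forming C3–C4 instead of C2–C3, with a non-nucleophilic base, and gives 9.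

2. Step 3. Acylation may stop at the phenol oxygen without migration to carbon, or the acid may degrade or acylate the wrong position in hot BF3·OEt2. The fallback sets out from umbelliferone 1 and comes back at 6, building the ether bond last instead of the aryl–carbonyl bond. Purchased 1-(2-hydroxy-4,5-dimethoxyphenyl)ethanone F3 would be benzylated (BnBr, K2CO3, DMF) to 1-[2-(benzyloxy)-4,5-dimethoxyphenyl]ethanone F4. Side-chain bromination with phenyltrimethylammonium tribromide in THF would give 1-[2-(benzyloxy)-4,5-dimethoxyphenyl]-2-bromoethanone F5. Alkylation of 1 with F5 (K2CO3, acetone) would give 7-{2-[2-(benzyloxy)-4,5-dimethoxyphenyl]-2-oxoethoxy}-2H-chromen-2-one F6. BCl3 in CH2Cl2 at −78 °C should then cleave the benzyl ether ortho to the carbonyl by chelation-assisted dealkylation and release 6.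

3. Step 6. Sulfur–oxygen cleavage or hydrolysis of the triflate back to the 4-hydroxycoumarin may outpace oxidative addition at C4, which is flanked by the aryloxy group, or hydride transfer may be slow enough for the catalyst to decompose. The fallback sets out from 9 and comes back at 11, replacing steps 5 and 6. POCl3 with benzyltriethylammonium chloride in MeCN at reflux would give 4-chloro-6,7-dimethoxy-3-[(2-oxo-2H-chromen-7-yl)oxy]-2H-chromen-2-one F7. Zn dust in AcOH/EtOH at reflux should then remove the chlorine of this vinylogous acyl chloride by dissolving-metal reduction to give 11.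

**Further compounds**

F1 | step 4 | methyl 2-hydroxy-4,5-dimethoxybenzoate (purchased) | COC(=O)c1cc(OC)c(OC)cc1O
F2 | step 4 | methyl 4,5-dimethoxy-2-({[(2-oxo-2H-chromen-7-yl)oxy]acetyl}oxy)benzoate | COC(=O)c1cc(OC)c(OC)cc1OC(=O)COc1ccc2ccc(=O)oc2c1
F3 | step 3 | 1-(2-hydroxy-4,5-dimethoxyphenyl)ethanone (purchased) | CC(=O)c1cc(OC)c(OC)cc1O
F4 | step 3 | 1-[2-(benzyloxy)-4,5-dimethoxyphenyl]ethanone | CC(=O)c1cc(OC)c(OC)cc1OCc1ccccc1
F5 | step 3 | 1-[2-(benzyloxy)-4,5-dimethoxyphenyl]-2-bromoethanone | BrCC(=O)c1cc(OC)c(OC)cc1OCc1ccccc1
F6 | step 3 | 7-{2-[2-(benzyloxy)-4,5-dimethoxyphenyl]-2-oxoethoxy}-2H-chromen-2-one | COc1cc(OCc2ccccc2)c(cc1OC)C(=O)COc1ccc2ccc(=O)oc2c1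
F7 | step 6 | 4-chloro-6,7-dimethoxy-3-[(2-oxo-2H-chromen-7-yl)oxy]-2H-chromen-2-one | COc1cc2c(Cl)c(Oc3ccc4ccc(=O)oc4c3)c(=O)oc2cc1OC
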